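The isoflavone is cut across ring C at C3–C4 and O1–C2. The carbonyl carbon C4 and the ring oxygen O1 are attached to the adjacent ring A carbons C4a and C8a, exactly as the formyl carbon and the hydroxyl of a salicylaldehyde, and C2 carries only hydrogen, so a silyl group that is removed later can occupy C2 and orient an alkyne. One rhodium-catalysed oxidative annulation therefore joins 2-hydroxy-4,6-dimethoxybenzaldehyde to a 1-aryl-2-trimethylsilyl alkyne that already carries both prenyl ethers of ring B, making two bonds and ring C at once. The alkyne comes from 3,4-dihydroxybenzaldehyde in three steps, and fluoride removes silicon at the end.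

Key step: step 4

Assumption: in the annulation the silyl-bearing alkyne carbon is taken to end up on rhodium, and so on O1, as silyl alkynes do in Larock-type heteroannulations; this orientation is argued by analogy and is the one place where the route carries real risk.

Step 1
Reactants: 1 3,4-dihydroxybenzaldehyde; 2 prenyl bromide (1-bromo-3-methylbut-2-ene)
Product: 3 3,4-bis(3-methylbut-2-enyloxy)benzaldehyde
Conditions: K2CO3 (3 equiv), 2 (2.4 equiv), DMF, rt to 50 °C
Reagents that add atoms: none
Why: Double Williamson ether synthesis: both phenoxides displace bromide from the primary allylic halide (SN2), and the non-enolisable aldehyde is inert to carbonate.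

Step 2
Reactants: 3 3,4-bis(3-methylbut-2-enyloxy)benzaldehyde
Product: 5 4-ethynyl-1,2-bis(3-methylbut-2-enyloxy)benzene, via diazoalkene 4 (not isolated)
Conditions: dimethyl (1-diazo-2-oxopropyl)phosphonate (1.3 equiv), K2CO3 (2 equiv), MeOH, 0 °C to rt
Reagents that add atoms: dimethyl (1-diazo-2-oxopropyl)phosphonate (Ohira–Bestmann reagent), COP(=O)(OC)C(=[N+]=[N-])C(C)=O
Why: Seyferth–Gilbert homologation in its Ohira–Bestmann form: methanolysis frees the diazomethylphosphonate anion, Horner–Wadsworth–Emmons-type olefination of the aldehyde gives diazoalkene 4, and loss of N2 with a 1,2-hydrogen shift of the alkylidene carbene should deliver the terminal alkyne under mild base that leaves aryl prenyl ethers untouched.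

Step 3
Reactants: 5 4-ethynyl-1,2-bis(3-methylbut-2-enyloxy)benzene
Product: 7 {[3,4-bis(3-methylbut-2-enyloxy)phenyl]ethynyl}trimethylsilane, via lithium acetylide 6 (not isolated)
Conditions: n-BuLi (1.05 equiv), THF, −78 °C; then Me3SiCl (1.2 equiv), −78 °C to rt
Reagents that add atoms: chlorotrimethylsilane, C[Si](C)(C)Cl
Why: Acetylide formation and C-silylation: at −78 °C the sp C–H bond is by far the most acidic site, so neither the allylic ether methylenes nor the arene should be metalated before the acetylide is trapped by the chlorosilane.

Step 4
Reactants: 7 {[3,4-bis(3-methylbut-2-enyloxy)phenyl]ethynyl}trimethylsilane; 8 2-hydroxy-4,6-dimethoxybenzaldehyde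
Product: 9 3-[3,4-bis(3-methylbut-2-enyloxy)phenyl]-5,7-dimethoxy-2-(trimethylsilyl)chromen-4-one
Conditions: [Cp*RhCl2]2 (2.5 mol%), anhydrous Cu(OAc)2 (2.2 equiv), 8 (1.2 equiv), o-xylene, 110 °C, N2
Reagents that add atoms: none
Why: Chloride–acetate exchange gives a Cp*Rh acetate of trivalent rhodium to which the phenoxide of 8 binds, and acetate-assisted cleavage of the formyl C–H bond gives a five-membered acyl rhodacycle. Alkyne 7 inserts into the Rh–acyl bond so that the acyl carbon bonds to the aryl-bearing carbon (C3–C4) while rhodium keeps the silyl-bearing carbon; C–O reductive elimination from the seven-membered oxa-rhodacycle then forms O1–C2, so ring C is closed by reductive elimination in a formal [4+2] oxidative annulation, and the monovalent rhodium released is reoxidised by two equivalents of Cu(OAc)2. The closest known reaction type is the Cp*Rh-catalysed oxidative annulation of salicylaldehydes with internal alkynes to 2,3-disubstituted chromones. No stereocentre is formed. The selectivity needed is the orientation of insertion (ring B at C3): the trimethylsilyl group is bulkier than the aryl group and stabilises a neighbouring carbon–metal bond, so it should end next to rhodium as in Larock-type heteroannulations of silyl alkynes, and the electron-rich aryl group makes its own alkyne carbon the better acceptor of the acyl group. Chemoselectivity for the formyl C–H bond follows from the phenol chelate, the methoxy group at C5 blocks a second, carbonyl-directed C–H activation of the product, and the trisubstituted prenyl alkenes are poor ligands for rhodium.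

Step 5
Reactants: 9 3-[3,4-bis(3-methylbut-2-enyloxy)phenyl]-5,7-dimethoxy-2-(trimethylsilyl)chromen-4-one
Product: 10 Glabrescione B (3-[3,4-bis(3-methylbut-2-enyloxy)phenyl]-5,7-dimethoxychromen-4-one)
Conditions: (n-Bu)4NF·3H2O (1.2 equiv), THF, 0 °C to rt
Reagents that add atoms: none
Why: Fluoride-induced protodesilylation: fluoride adds to silicon and the C2–Si bond, which sits on the electron-poor, oxygen-bearing vinylic carbon of the pyranone, should break with protonation by the water of hydration; methyl and prenyl ethers are inert, and the short, cold exposure is meant to keep hydroxide from opening ring C (any 9 that loses silicon already in step 4 is simply 10).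

Compound list (no compound has a stereocentre or a stereogenic double bond)
1 | 3,4-dihydroxybenzaldehyde | O=Cc1ccc(O)c(O)c1 | starting material
2 | prenyl bromide (1-bromo-3-methylbut-2-ene) | CC(C)=CCBr | starting material
3 | 3,4-bis(3-methylbut-2-enyloxy)benzaldehyde | O=Cc1ccc(OCC=C(C)C)c(OCC=C(C)C)c1 | intermediate
4 | 4-(2-diazoethenyl)-1,2-bis(3-methylbut-2-enyloxy)benzene (diazoalkene) | [N-]=[N+]=C=Cc1ccc(OCC=C(C)C)c(OCC=C(C)C)c1 | intermediate
5 | 4-ethynyl-1,2-bis(3-methylbut-2-enyloxy)benzene | C#Cc1ccc(OCC=C(C)C)c(OCC=C(C)C)c1 | intermediate
6 | {[3,4-bis(3-methylbut-2-enyloxy)phenyl]ethynyl}lithium (lithium acetylide) | [Li]C#Cc1ccc(OCC=C(C)C)c(OCC=C(C)C)c1 | intermediate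
7 | {[3,4-bis(3-methylbut-2-enyloxy)phenyl]ethynyl}trimethylsilane | C[Si](C)(C)C#Cc1ccc(OCC=C(C)C)c(OCC=C(C)C)c1 | intermediate
8 | 2-hydroxy-4,6-dimethoxybenzaldehyde | COc1cc(O)c(C=O)c(OC)c1 | starting material
9 | 3-[3,4-bis(3-methylbut-2-enyloxy)phenyl]-5,7-dimethoxy-2-(trimethylsilyl)chromen-4-one | COc1cc(OC)c2c(=O)c(-c3ccc(OCC=C(C)C)c(OCC=C(C)C)c3)c([Si](C)(C)C)oc2c1 | intermediate
10 | Glabrescione B | COc1cc(OC)c2c(=O)c(-c3ccc(OCC=C(C)C)c(OCC=C(C)C)c3)coc2c1 | target

Total step count: 5
Longest linear sequence: 5 steps (1 → 3 → 5 → 7 → 9 → 10); 8 is bought and enters at step 4.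

Steps most likely to fail

1. Step 4. The insertion may take the opposite or a mixed orientation. The alkynyl C–Si bond may also be cleaved by acetate and copper before insertion, followed by oxidative dimerisation of the freed alkyne. Rhodium may further decarbonylate the acyl intermediate or engage the prenyl alkenes. Fallback: abandon the annulation for the classical deoxybenzoin construction, with prenylation last. Commercial 3,5-dimethoxyphenol is acylated with commercial 3,4-dihydroxyphenylacetic acid in BF3·OEt2 at 80–90 °C (Friedel–Crafts acylation ortho to the chelating phenol) to give 2-(3,4-dihydroxyphenyl)-1-(2-hydroxy-4,6-dimethoxyphenyl)ethanone F1. DMF, BF3·OEt2 and MsCl at 60–80 °C then formylate the methylene and close the pyranone to 3-(3,4-dihydroxyphenyl)-5,7-dimethoxychromen-4-one F2. Alkylation of the catechol with prenyl bromide 2 (K2CO3, acetone, reflux), as in step 1, should give 10. Among the numbered compounds the fallback sets out from 2, together with the two commercial compounds named, and comes back to the route at 10.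

2. Step 5. Hydroxide or fluoride may add at C2 and open ring C, or the C–Si bond may cleave too slowly for the lactone-like ring to survive. Fallback: make the ring opening the intended reaction and rebuild C2. From 9, aqueous KOH in EtOH at reflux should degrade the pyranone (addition at C2, then retro-Claisen loss of the silyl-bearing carbon) to 2-[3,4-bis(3-methylbut-2-enyloxy)phenyl]-1-(2-hydroxy-4,6-dimethoxyphenyl)ethanone F3; this is the classical alkaline degradation of an isoflavone to its deoxybenzoin. F3 is then condensed with N,N-dimethylformamide dimethyl acetal (toluene, 100 °C), and the enaminone closes onto the phenol to give 10. The fallback sets out from 9 and comes back at 10.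

3. Step 2. Olefination of the electron-rich aldehyde by the diazophosphonate anion may be sluggish, or methanol may intercept the carbene. Fallback: a Corey–Fuchs sequence. From 3, CBr4 and PPh3 in CH2Cl2 at 0 °C (Et3N present to scavenge acid) should give 4-(2,2-dibromoethenyl)-1,2-bis(3-methylbut-2-enyloxy)benzene F4. n-BuLi (2.1 equiv) in THF at −78 °C converts F4 by bromine–lithium exchange and Fritsch–Buttenberg–Wiechell rearrangement into lithium acetylide 6, which is quenched in the same flask with Me3SiCl. The fallback sets out from 3 and comes back at 7, passing by 5.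

Further compounds
F1 | step 4 | 2-(3,4-dihydroxyphenyl)-1-(2-hydroxy-4,6-dimethoxyphenyl)ethanone | O=C(Cc1ccc(O)c(O)c1)c1c(O)cc(OC)cc1OC
F2 | step 4 | 3-(3,4-dihydroxyphenyl)-5,7-dimethoxychromen-4-one | COc1cc(OC)c2c(=O)c(-c3ccc(O)c(O)c3)coc2c1
F3 | step 5 | 2-[3,4-bis(3-methylbut-2-enyloxy)phenyl]-1-(2-hydroxy-4,6-dimethoxyphenyl)ethanone | O=C(Cc1ccc(OCC=C(C)C)c(OCC=C(C)C)c1)c1c(O)cc(OC)cc1OC
F4 | step 2 | 4-(2,2-dibromoethenyl)-1,2-bis(3-methylbut-2-enyloxy)benzene | BrC(Br)=Cc1ccc(OCC=C(C)C)c(OCC=C(C)C)c1
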